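The ratio of Saturday's incoming ligand to Thursday's is 3.67, and the question is whether the loss of starting complex follows it.

| setting | Thursday's | Saturday's | zeta | theta | epsilon |
|---|---|---|---|---|---|
| starting complex | 0.068 M (fed, over 6.0 min) | 0.068 M (fed, over 6.0 min) | 0.068 M (fed, over 6.0 min) | 0.068 M (fed, over 6.0 min) | 0.068 M (fed, over 6.0 min) |
| incoming ligand | 0.12 M | 0.44 M | 0.270 M | 0.140 M | 0.540 M |
| remark | run made earlier | run made earlier |  |  |  |
| time |  |  | 12 min | 12 min | 12 min |

| run | time / min | starting complex / % | complex with one exchanged / % |
|---|---|---|---|
| Thursday's | 1.50 | 26 | 0 |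
| Thursday's | 3.00 | 45 | 5 |
| Thursday's | 5.00 | 73 | 10 |
| Thursday's | 6.00 | 87 | 13 |
| Thursday's | 8.00 | 78 | 18 |
| Saturday's | 1.50 | 21 | 2 |
| Saturday's | 3.00 | 35 | 9 |
| Saturday's | 5.00 | 54 | 21 |
| Saturday's | 6.00 | 61 | 28 |
| Saturday's | 8.00 | 42 | 31 |

(scatter of a reading: 1.5 percentage points)

* part of the starting complex that has reacted at the end, zeta
* part of the starting complex that has reacted at the end, theta
* part of the starting complex that has reacted at the end, epsilon
* what raising the concentration of incoming ligand from its lowest to its highest value here does to the part of the starting complex that has reacted (changes below 5 percentage points count as none) (it rises / it falls / no change)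

After the feed, the logarithm of the fall in starting complex reads 0.0546 min⁻¹ on Thursday and 0.187 min⁻¹ on Saturday. That ratio is 3.42, so the order in incoming ligand reads 0.946. The loss is treated as pseudo-first-order, and the quantity carried is the loss constant, the rate of loss of starting complex per molar of incoming ligand. Saturday's fall gives a reading of it:

K = 0.00707 M⁻¹ s⁻¹

A second way uses the level at the end of Saturday's feed. Dosed material has on average spent half the dosing time in the flask, which gives 0.00624 M⁻¹ s⁻¹. The two ways part, and a test shows which one cheats. With x = K·c·t_f, where c is the charge of incoming ligand and t_f the dosing time, K predicts 1.12 for x on Saturday. The average of the exponential over the dose then gives 60.2%, against a reading of 61% with scatter 1.5 percentage points. The mean age gives 57.1%. The shortcut cheats, because an average of exponentials lies above the exponential of the average age.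

The part left at time t is then:

left = (1 − e^(−x))/x · e^(−K·c·(t − t_f))

With ligand held at its charge, this reckoning gives 63.6% reacted for zeta and 41.1% for theta. Epsilon keeps 13.8%.

The forecast, using “slightly depleted average ligand levels”, says 59% for zeta, 38% for theta and 84% for epsilon, lower than this reckoning for zeta and theta, and of the trend with incoming ligand, it rises.

The flasks give 57.4% for zeta, 35.7% for theta and 82.0% for epsilon; of the trend with incoming ligand, it rises, by 46 points.

    starting complex + incoming ligand ⇌ leaving ligand + complex with one exchanged (K = 0.0680, k = 0.00780 M⁻¹ s⁻¹)
    complex with one exchanged + incoming ligand ⇌ leaving ligand + complex with two exchanged (K = 0.670, k = 0.00280 M⁻¹ s⁻¹)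
    complex with two exchanged + incoming ligand ⇌ leaving ligand + complex with three exchanged (K = 6.60, k = 0.0140 M⁻¹ s⁻¹)
    complex with three exchanged + incoming ligand ⇌ leaving ligand + complex with four exchanged (K = 0.910, k = 0.00610 M⁻¹ s⁻¹)
    leaving ligand + incoming ligand ⇌ idle adduct, settled at all times (K = 300 M⁻¹)
    complex with one exchanged + incoming ligand → over-reaction product (k = 0.00600 M⁻¹ s⁻¹)

In epsilon, starting complex went by the first exchange, forward half-life 3.2 min at 5.58 min, while 66% of the incoming ligand still stood free at 12.0 min. Complex with one exchanged meanwhile passed to over-reaction product, which stood at 38.2% at 12.0 min, with starting complex at 18% against the reckoned 13.8%. Theta's incoming ligand lowered to 0.116 M moves its answer by 5 points from 35.7%, below the forecast's low end, 33%.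

Epsilon left until 50 min: K gives 0.00229% of starting complex left. The flask holds 0.36%, more by 2.20 powers of ten, with 99.6% reacted.

The data were generated by integration for substances that don't exist; scatter was added.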